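**Retrosynthetic overview**

1. Target 17 ⇐ hydrogenolysis of the C5–O benzyl ether of 16; both acetates ⇐ one acetylation of the phenol/secondary-alcohol pair 15 ⇐ MOM ether 14.
2. Key disconnection: the bond between the benzylic CH2 and the carbinol carbon C2 of the pentadecyl chain of 14, made by lithiation–borylation. The (–)-sparteine-lithiated tetradecyl 2,4,6-triisopropylbenzoate (the carbinol carbon with reversed polarity, a chiral carbenoid) inserts into the C–B bond of benzylboronic ester 8 by a 1,2-benzyl shift; C–B is then oxidised to C–O.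
3. Enabling feature: the oxygen on C2 of the pentadecyl chain. As a hindered benzoate it acidifies and directs removal of one enantiotopic hydrogen on that carbon and then acts as the leaving group. It sits next to the benzylic CH2 on C1 of the benzene ring, a carbon that carries boron and migrates readily.
4. 8 ⇐ aryl bromide 5 + ClCH2Bpin; 5 ⇐ 5-bromovanillin (Br marks ring carbon C1; the formyl group becomes the C5 oxygen by Baeyer–Villiger oxidation); 10 ⇐ 1-bromotetradecane.
5. No ring is formed in the route; the benzene ring is carried from 5-bromovanillin throughout.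

Key step: step 6

Remark: the stereocentre of the target is read as (R) (O > CH2Ar > CH2-alkyl > H); the route is drawn for (2R)-1-(2-acetoxy-5-hydroxy-3-methoxyphenyl)pentadecan-2-yl acetate.

**Route**

Step 1
Reactants: 1 5-bromovanillin (3-bromo-4-hydroxy-5-methoxybenzaldehyde)
Product: 2 3-bromo-5-methoxy-4-(methoxymethoxy)benzaldehyde
Conditions: MOMCl, K2CO3, DMF, 0 °C → rt
Reagents that add atoms: chloromethyl methyl ether (MOMCl), COCCl
Why: Williamson-type O-alkylation of the acidic ortho-bromophenoxide gives the MOM ether, and the aldehyde is untouched.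

Step 2
Reactants: 2 3-bromo-5-methoxy-4-(methoxymethoxy)benzaldehyde
Product: 4 3-bromo-5-methoxy-4-(methoxymethoxy)phenol, via aryl formate 3 (not isolated)
Conditions: mCPBA, CH2Cl2, 0 °C → rt; aq. Na2SO3/NaHCO3 wash; then K2CO3 (cat.), MeOH, rt
Reagents that add atoms: 3-chloroperoxybenzoic acid (mCPBA), O=C(OO)c1cccc(Cl)c1
Why: Baeyer–Villiger (Dakin-type) oxidation, in which the para-alkoxy group should make aryl migration faster than hydride migration; the formate is then cleaved by mild methanolysis that leaves the MOM ether intact.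

Step 3
Reactants: 4 3-bromo-5-methoxy-4-(methoxymethoxy)phenol
Product: 5 5-(benzyloxy)-1-bromo-3-methoxy-2-(methoxymethoxy)benzene
Conditions: BnBr, K2CO3, DMF, rt
Reagents that add atoms: benzyl bromide, BrCc1ccccc1
Why: Williamson ether synthesis on the only free, unhindered phenoxide.

Step 4
Reactants: 5 5-(benzyloxy)-1-bromo-3-methoxy-2-(methoxymethoxy)benzene
Product: 8 2-[5-(benzyloxy)-3-methoxy-2-(methoxymethoxy)benzyl]-4,4,5,5-tetramethyl-1,3,2-dioxaborolane, via aryllithium 6 (not isolated), via chloromethyl boronate complex 7 (not isolated)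
Conditions: n-BuLi, THF, –78 °C; then ClCH2Bpin, –78 °C → rt
Reagents that add atoms: 2-(chloromethyl)-4,4,5,5-tetramethyl-1,3,2-dioxaborolane (ClCH2Bpin), ClCB1OC(C)(C)C(C)(C)O1
Why: Bromine–lithium exchange (helped by chelation of lithium by the ortho-OMOM oxygen) outruns any deprotonation at –78 °C; the aryllithium adds to boron and the ate complex undergoes a 1,2-aryl shift with loss of chloride on warming (Matteson-type homologation from the halomethylboronate side).

Step 5
Reactants: 9 1-bromotetradecane
Product: 10 tetradecyl 2,4,6-triisopropylbenzoate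
Conditions: 2,4,6-triisopropylbenzoic acid, K2CO3, DMF, 60 °C
Reagents that add atoms: 2,4,6-triisopropylbenzoic acid, CC(C)c1cc(C(C)C)c(C(O)=O)c(C(C)C)c1
Why: SN2 O-alkylation of the hindered carboxylate by the primary bromide, the usual way to esters of 2,6-disubstituted benzoic acids.

Step 6
Reactants: 10 tetradecyl 2,4,6-triisopropylbenzoate; 8 2-[5-(benzyloxy)-3-methoxy-2-(methoxymethoxy)benzyl]-4,4,5,5-tetramethyl-1,3,2-dioxaborolane
Product: 14 (2R)-1-[5-(benzyloxy)-3-methoxy-2-(methoxymethoxy)phenyl]pentadecan-2-ol, via lithiated benzoate 11 (not isolated), via boronate complex 12 (not isolated), via secondary boronic ester 13 (not isolated)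
Conditions: 10 (1.3 equiv), s-BuLi (1.25 equiv), (–)-sparteine (1.3 equiv), Et2O, –78 °C, 5 h; then 8 (1.0 equiv), –78 °C, 1 h; then 35 °C, 12 h; then NaOH, 30% H2O2, THF/H2O, 0 °C → rt
Reagents that add atoms: hydrogen peroxide, OO
Why: s-BuLi/(–)-sparteine removes the pro-S α-hydrogen of 10, the ester carbonyl holding lithium so that 11 stays configurationally stable at –78 °C; 11 adds to boron of 8 with retention to give 12, the benzylic CH2 then migrates from boron to carbon anti to the departing triisopropylbenzoate (1,2-metalate rearrangement, inversion at carbon) to form the ArCH2–CH bond in (R)-13, and basic peroxide replaces boron by oxygen with retention. The closest known reaction type is the Hoppe–Matteson–Aggarwal lithiation–borylation of primary alkyl 2,4,6-triisopropylbenzoates with primary and benzylic pinacol boronic esters. No ring is closed. The single new stereocentre is under reagent control by (–)-sparteine: the (S)-carbenoid is carried through retention, inversion and retention to the (R)-carbinol. The step needs selection between the enantiotopic α-hydrogens, attack at boron instead of deprotonation of the benzylic C–H of 8, and migration of carbon instead of a pinacol oxygen; these should be secured by the chelated sparteine complex, by fast ate formation at –78 °C with 8 as the limiting component and no free s-BuLi, and by the single carbon ligand on boron facing an excellent benzoate leaving group. The MOM, benzyl and methyl ethers are inert to 11 and to basic peroxide.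

Step 7
Reactants: 14 (2R)-1-[5-(benzyloxy)-3-methoxy-2-(methoxymethoxy)phenyl]pentadecan-2-ol
Product: 15 4-(benzyloxy)-2-[(2R)-2-hydroxypentadecyl]-6-methoxyphenol
Conditions: conc. HCl (cat.), MeOH, 40 °C
Reagents that add atoms: none
Why: Acid-catalysed acetal exchange with methanol removes the aryl MOM group, while the benzyl ether, the methyl ether and the non-benzylic secondary alcohol do not ionise under these conditions.

Step 8
Reactants: 15 4-(benzyloxy)-2-[(2R)-2-hydroxypentadecyl]-6-methoxyphenol
Product: 16 (2R)-1-[2-acetoxy-5-(benzyloxy)-3-methoxyphenyl]pentadecan-2-yl acetate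
Conditions: Ac2O, pyridine, DMAP (cat.), CH2Cl2, rt
Reagents that add atoms: acetic anhydride, CC(=O)OC(C)=O
Why: DMAP-catalysed acylation should acetylate the hindered phenol and the secondary alcohol in one operation without touching the stereocentre.

Step 9
Reactants: 16 (2R)-1-[2-acetoxy-5-(benzyloxy)-3-methoxyphenyl]pentadecan-2-yl acetate
Product: 17 (2R)-1-(2-acetoxy-5-hydroxy-3-methoxyphenyl)pentadecan-2-yl acetate
Conditions: H2 (1 atm), 10% Pd/C, EtOAc, rt
Reagents that add atoms: none
Why: Palladium-catalysed hydrogenolysis cleaves only the benzylic C–O bond of the benzyl ether; the carbinol acetate is homobenzylic and, like the aryl acetate, is not hydrogenolysed, and the neutral medium gives no path for acetyl migration.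

**Compound list**

1 | 5-bromovanillin (3-bromo-4-hydroxy-5-methoxybenzaldehyde) | O=Cc1cc(Br)c(O)c(OC)c1 | starting material
2 | 3-bromo-5-methoxy-4-(methoxymethoxy)benzaldehyde | O=Cc1cc(Br)c(OCOC)c(OC)c1 | intermediate
3 | 3-bromo-5-methoxy-4-(methoxymethoxy)phenyl formate (not isolated) | O=COc1cc(Br)c(OCOC)c(OC)c1 | intermediate
4 | 3-bromo-5-methoxy-4-(methoxymethoxy)phenol | Oc1cc(Br)c(OCOC)c(OC)c1 | intermediate
5 | 5-(benzyloxy)-1-bromo-3-methoxy-2-(methoxymethoxy)benzene | COCOc1c(Br)cc(OCc2ccccc2)cc1OC | intermediate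
6 | [5-(benzyloxy)-3-methoxy-2-(methoxymethoxy)phenyl]lithium (not isolated) | COCOc1c([Li])cc(OCc2ccccc2)cc1OC | intermediate
7 | lithium [5-(benzyloxy)-3-methoxy-2-(methoxymethoxy)phenyl](chloromethyl)(pinacolato)borate (not isolated) | [Li+].COCOc1c(cc(OCc2ccccc2)cc1OC)[B-]1(CCl)OC(C)(C)C(C)(C)O1 | intermediate
8 | 2-[5-(benzyloxy)-3-methoxy-2-(methoxymethoxy)benzyl]-4,4,5,5-tetramethyl-1,3,2-dioxaborolane | COCOc1c(CB2OC(C)(C)C(C)(C)O2)cc(OCc3ccccc3)cc1OC | intermediate
9 | 1-bromotetradecane | CCCCCCCCCCCCCCBr | starting material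
10 | tetradecyl 2,4,6-triisopropylbenzoate | CCCCCCCCCCCCCCOC(=O)c1c(C(C)C)cc(C(C)C)cc1C(C)C | intermediate
11 | (S)-1-lithiotetradecyl 2,4,6-triisopropylbenzoate, as its (–)-sparteine complex (not isolated) | CCCCCCCCCCCCC[C@H]([Li])OC(=O)c1c(C(C)C)cc(C(C)C)cc1C(C)C | intermediate
12 | lithium (S)-boronate complex of 11 and 8 (not isolated) | [Li+].CCCCCCCCCCCCC[C@H]([B-]1(Cc2cc(OCc3ccccc3)cc(OC)c2OCOC)OC(C)(C)C(C)(C)O1)OC(=O)c1c(C(C)C)cc(C(C)C)cc1C(C)C | intermediate
13 | 2-{(2R)-1-[5-(benzyloxy)-3-methoxy-2-(methoxymethoxy)phenyl]pentadecan-2-yl}-4,4,5,5-tetramethyl-1,3,2-dioxaborolane (not isolated) | CCCCCCCCCCCCC[C@H](Cc1cc(OCc2ccccc2)cc(OC)c1OCOC)B1OC(C)(C)C(C)(C)O1 | intermediate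
14 | (2R)-1-[5-(benzyloxy)-3-methoxy-2-(methoxymethoxy)phenyl]pentadecan-2-ol | CCCCCCCCCCCCC[C@H](Cc1cc(OCc2ccccc2)cc(OC)c1OCOC)O | intermediate
15 | 4-(benzyloxy)-2-[(2R)-2-hydroxypentadecyl]-6-methoxyphenol | CCCCCCCCCCCCC[C@H](Cc1cc(OCc2ccccc2)cc(OC)c1O)O | intermediate
16 | (2R)-1-[2-acetoxy-5-(benzyloxy)-3-methoxyphenyl]pentadecan-2-yl acetate | CCCCCCCCCCCCC[C@H](Cc1cc(OCc2ccccc2)cc(OC)c1OC(C)=O)OC(C)=O | intermediate
17 | (2R)-1-(2-acetoxy-5-hydroxy-3-methoxyphenyl)pentadecan-2-yl acetate | CCCCCCCCCCCCC[C@H](Cc1cc(O)cc(OC)c1OC(C)=O)OC(C)=O | target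

**Summary**

Total step count: 9. Longest linear sequence: 8 steps (steps 1–4 and 6–9; step 5 is the one-step side branch).

Steps most likely to fail:

1. Step 6. The deprotonation may be incomplete or insufficiently enantioselective; 11 may deprotonate the benzylic C–H next to boron in 8 instead of adding to boron; or the 1,2-shift may be slow enough for the ate complex to revert. The fallback replaces reagent control by auxiliary control (Matteson homologation); it sets out from 8 and returns at 14. 8 is transesterified with (1R,2R,3S,5R)-(–)-pinanediol (Et2O, rt) to the pinanediol benzylboronate F1. LiCHCl2 (from CH2Cl2 and n-BuLi, THF, –100 °C), then ZnCl2 and warming to rt, inserts a CHCl unit into the benzyl–boron bond, so the same CH2–CH bond is formed under control of the diol, and should give the (αR)-α-chloro boronic ester F2. Tridecylmagnesium bromide (THF, –78 °C → rt) displaces chloride with inversion through a second 1,2-shift to give the secondary pinanediol boronic ester F3, and NaOH/H2O2 converts F3 into 14.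

2. Step 4. The aryl 1,2-shift from the hindered, electron-rich ate complex may stall, so that work-up returns protodeboronated arene; the aryllithium may also be alkylated by the 1-bromobutane formed in the exchange. The fallback separates C–B formation from the one-carbon insertion; it sets out from 5 and returns at 8. Miyaura borylation of 5 (B2pin2, PdCl2(dppf), KOAc, dioxane, 80 °C) gives 2-[5-(benzyloxy)-3-methoxy-2-(methoxymethoxy)phenyl]-4,4,5,5-tetramethyl-1,3,2-dioxaborolane F4, which is homologated with LiCH2Cl generated in situ (BrCH2Cl, n-BuLi, THF, –78 °C → rt) to 8.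

3. Step 2. On the bromine-deactivated ring, hydride migration may compete with aryl migration (over-oxidation to the benzoic acid), and the 3-chlorobenzoic acid formed may strip the MOM group. The fallback oxidises before protection; it sets out from 1 and returns at 4. Dakin oxidation of the free para-hydroxy aldehyde 1 (H2O2, aq. NaOH, rt) gives 2-bromo-6-methoxybenzene-1,4-diol F5. The unhindered hydroxyl is silylated selectively (TBSCl, imidazole, CH2Cl2, 0 °C) to 2-bromo-4-[(tert-butyldimethylsilyl)oxy]-6-methoxyphenol F6. The hindered hydroxyl is converted to its MOM ether (MOMCl, K2CO3, DMF) to give [3-bromo-5-methoxy-4-(methoxymethoxy)phenoxy](tert-butyl)dimethylsilane F7, and TBAF (THF, 0 °C) releases 4.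

Further compounds
F1 | step 6 | (1R,2R,3S,5R)-pinanediol [5-(benzyloxy)-3-methoxy-2-(methoxymethoxy)benzyl]boronate | C[C@]1([C@@H]2C[C@@H](C2(C)C)C[C@@H]1O3)OB3Cc1cc(OCc2ccccc2)cc(OC)c1OCOC
F2 | step 6 | (1R,2R,3S,5R)-pinanediol {(1R)-2-[5-(benzyloxy)-3-methoxy-2-(methoxymethoxy)phenyl]-1-chloroethyl}boronate | C[C@]1([C@@H]2C[C@@H](C2(C)C)C[C@@H]1O3)OB3[C@@H](Cl)Cc1cc(OCc2ccccc2)cc(OC)c1OCOC
F3 | step 6 | (1R,2R,3S,5R)-pinanediol {(2R)-1-[5-(benzyloxy)-3-methoxy-2-(methoxymethoxy)phenyl]pentadecan-2-yl}boronate | C[C@]1([C@@H]2C[C@@H](C2(C)C)C[C@@H]1O3)OB3[C@H](CCCCCCCCCCCCC)Cc1cc(OCc2ccccc2)cc(OC)c1OCOC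
F4 | step 4 | 2-[5-(benzyloxy)-3-methoxy-2-(methoxymethoxy)phenyl]-4,4,5,5-tetramethyl-1,3,2-dioxaborolane | COCOc1c(B2OC(C)(C)C(C)(C)O2)cc(OCc3ccccc3)cc1OC
F5 | step 2 | 2-bromo-6-methoxybenzene-1,4-diol | Oc1cc(Br)c(O)c(OC)c1
F6 | step 2 | 2-bromo-4-[(tert-butyldimethylsilyl)oxy]-6-methoxyphenol | CC(C)(C)[Si](C)(C)Oc1cc(Br)c(O)c(OC)c1
F7 | step 2 | [3-bromo-5-methoxy-4-(methoxymethoxy)phenoxy](tert-butyl)dimethylsilane | CC(C)(C)[Si](C)(C)Oc1cc(Br)c(OCOC)c(OC)c1
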